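**Assumption:** Kuwanon T has no stereocentre and no E/Z-stereogenic alkene (both prenyl groups end in CMe2), so it is achiral. The "single enantiomer" requirement is therefore moot and no stereocontrol is needed. The route, including the proposed key step, is a design on paper and has not been run.

## Retrosynthetic overview

1. Kuwanon T (16) ⇐ tetra-MOM ether 15 by global acetal cleavage.
2. 15 ⇐ ynone 14 by a proposed Pd(0)-catalysed cycloisomerisation with O→C3 prenyl transfer, which forms the pyranone C-ring (the only ring built) and the C3–prenyl bond in one step.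
3. 14 ⇐ A-ring aldehyde 5 + B-ring aryl alkyne 12 (acetylide addition, then oxidation).
4. 5 ⇐ 2,4,6-trihydroxybenzaldehyde (bis-MOM, O-prenyl). 12 ⇐ resorcinol (two directed ortho-metalations: prenyl, then CHO; Ohira–Bestmann alkynylation).

## Forward route

**Step 1**
Reactants: 1 (2,4,6-trihydroxybenzaldehyde); 2 (chloromethyl methyl ether, MOMCl)
Product: 3, 2-hydroxy-4,6-bis(methoxymethoxy)benzaldehyde
Conditions: MOMCl (2.2 equiv), i-Pr2NEt, CH2Cl2, 0 °C → rt
Reagents that add atoms: MOMCl (2), COCCl
Why: Selective O-alkylation (acetal protection); one ortho OH stays hydrogen-bonded to the CHO and is much less nucleophilic, so bis-protection stops at the 4,6-diether.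

**Step 2**
Reactants: 3; 4 (prenyl bromide, 1-bromo-3-methylbut-2-ene)
Product: 5, 2-(3-methylbut-2-enyloxy)-4,6-bis(methoxymethoxy)benzaldehyde
Conditions: K2CO3, DMF, rt → 40 °C
Reagents that add atoms: prenyl bromide (4), CC(C)=CCBr
Why: Williamson etherification of the remaining phenol by SN2 at the primary allylic bromide; the temperature is far below that needed for aryl-Claisen rearrangement.

**Step 3**
Reactants: 6 (resorcinol); 2 (MOMCl)
Product: 7, 1,3-bis(methoxymethoxy)benzene
Conditions: NaH, DMF, 0 °C; MOMCl (2.4 equiv), 0 °C → rt
Reagents that add atoms: MOMCl (2), COCCl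
Why: Standard phenoxide alkylation (MOM protection), which also installs the two ortho-directing groups for steps 4 and 5.

**Step 4**
Reactants: 7; 4 (prenyl bromide)
Product: 8, 1,3-bis(methoxymethoxy)-2-(3-methylbut-2-enyl)benzene
Conditions: n-BuLi, THF, 0 °C → rt; then CuI (10 mol %), prenyl bromide, −78 °C → rt
Reagents that add atoms: prenyl bromide (4), CC(C)=CCBr
Why: Directed ortho-metalation at C2, the position flanked by both OMOM groups, followed by Cu-assisted α-selective allylic substitution to give the linear prenyl arene.

**Step 5**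
Reactants: 8; 9 (N,N-dimethylformamide)
Product: 10, 2,4-bis(methoxymethoxy)-3-(3-methylbut-2-enyl)benzaldehyde
Conditions: n-BuLi, TMEDA, THF, −20 → 0 °C; then DMF, −78 °C → rt; aq. NH4Cl
Reagents that add atoms: DMF (9), CN(C)C=O
Why: Second directed ortho-metalation, at the only remaining position ortho to an OMOM group (C4), then formylation with DMF; OMOM coordination favours ring lithiation over benzylic/allylic deprotonation.

**Step 6**
Reactants: 10; 11 (Ohira–Bestmann reagent, dimethyl (1-diazo-2-oxopropyl)phosphonate)
Product: 12, 1-ethynyl-2,4-bis(methoxymethoxy)-3-(3-methylbut-2-enyl)benzene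
Conditions: K2CO3, MeOH, 0 °C → rt
Reagents that add atoms: Ohira–Bestmann reagent (11), COP(=O)(OC)C(=[N+]=[N-])C(C)=O (supplies the terminal alkyne carbon)
Why: Seyferth–Gilbert/Ohira–Bestmann homologation (HWE olefination, N2 loss, 1,2-H shift of the alkylidene carbene); MOM ethers and the prenyl group are inert to K2CO3/MeOH.

**Step 7**
Reactants: 12; 5
Product: 13, (±)-1-[2-(3-methylbut-2-enyloxy)-4,6-bis(methoxymethoxy)phenyl]-3-[2,4-bis(methoxymethoxy)-3-(3-methylbut-2-enyl)phenyl]prop-2-yn-1-ol
Conditions: 12 (1.15 equiv), n-BuLi (1.1 equiv), THF, −78 °C; then 5, −78 → 0 °C; aq. NH4Cl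
Reagents that add atoms: none (both partners are the reactants)
Why: 1,2-Addition of a lithium acetylide to a non-enolisable aryl aldehyde; the carbinol centre is formed racemic deliberately because it is oxidised away in step 8.

**Step 8**
Reactants: 13
Product: 14, 1-[2-(3-methylbut-2-enyloxy)-4,6-bis(methoxymethoxy)phenyl]-3-[2,4-bis(methoxymethoxy)-3-(3-methylbut-2-enyl)phenyl]prop-2-yn-1-one
Conditions: activated MnO2 (15 equiv), CH2Cl2, rt
Reagents that add atoms: none
Why: Chemoselective MnO2 oxidation of a doubly activated (benzylic and propargylic) alcohol; prenyl alkenes, the aryl prenyl ether and the MOM acetals are untouched.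

**Step 9 (key step)**
Reactants: 14
Product: 15, 5,7-bis(methoxymethoxy)-2-[2,4-bis(methoxymethoxy)-3-(3-methylbut-2-enyl)phenyl]-3-(3-methylbut-2-enyl)-4H-chromen-4-one
Conditions: Pd2(dba)3 (2.5 mol %), Xantphos (6 mol %), 4 Å MS, degassed dry THF (0.05 M), 60 °C
Reagents that add atoms: none (isomerisation; 14 and 15 are constitutional isomers)
Why: Proposed new method: Pd(0) ionises the aryl prenyl ether (the leaving group is an ortho-acyl phenoxide) to a [(Xantphos)Pd(η3-prenyl)]+/phenoxide ion pair. The tethered phenoxide then adds 6-endo-dig (oxa-Michael) to the ynone, which gives a carbonyl-stabilised allenolate, whereas the 5-exo (aurone) mode would give an unstabilised vinyl anion. The C3 carbanion (or the equivalent vinyl-Pd(allyl) species) is captured by the π-prenyl unit at its unsubstituted terminus, closing the γ-pyrone and forming the linear C3–prenyl bond irreversibly, while any O-allylation is reversible under Pd(0). Aprotic, sieve-dried conditions suppress protonation to the 3-H flavone. The closest known reaction types are the Pd-catalysed cyclisation/allyl migration of o-allyloxyaryl alkynes to 3-allylbenzofurans, Pd-catalysed O→C allyl shifts and decarboxylative enolate allylation (enolate/π-allyl ion pairs), and base-mediated 6-endo cyclisation of o-hydroxyaryl ynones to flavones. To my knowledge the combination, with a prenyl group and an ynone giving a 3-prenylflavone, has not been demonstrated.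

**Step 10**
Reactants: 15
Product: 16, Kuwanon T, 2-[2,4-dihydroxy-3-(3-methylbut-2-enyl)phenyl]-5,7-dihydroxy-3-(3-methylbut-2-enyl)-4H-chromen-4-one
Conditions: 3 M aq. HCl/MeOH/THF (1:4:1), 40 °C, N2, monitored and stopped at full conversion
Reagents that add atoms: none
Why: Acid-catalysed acetal (MOM) hydrolysis of all four aryl ethers (the peri 5-OMOM cleaves fastest); dilute acid at mild temperature removes MOM faster than it promotes phenol–prenyl cyclisation to chromans.

## Compound list

1 | 2,4,6-trihydroxybenzaldehyde | O=Cc1c(O)cc(O)cc1O | starting material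
2 | chloromethyl methyl ether (MOMCl) | COCCl | starting material (reagent)
3 | 2-hydroxy-4,6-bis(methoxymethoxy)benzaldehyde | O=Cc1c(O)cc(OCOC)cc1OCOC | intermediate
4 | prenyl bromide | CC(C)=CCBr | starting material (reagent)
5 | 2-(3-methylbut-2-enyloxy)-4,6-bis(methoxymethoxy)benzaldehyde | O=Cc1c(OCC=C(C)C)cc(OCOC)cc1OCOC | intermediate
6 | resorcinol | Oc1cccc(O)c1 | starting material
7 | 1,3-bis(methoxymethoxy)benzene | COCOc1cccc(OCOC)c1 | intermediate
8 | 1,3-bis(methoxymethoxy)-2-(3-methylbut-2-enyl)benzene | COCOc1cccc(OCOC)c1CC=C(C)C | intermediate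
9 | N,N-dimethylformamide | CN(C)C=O | starting material (reagent)
10 | 2,4-bis(methoxymethoxy)-3-(3-methylbut-2-enyl)benzaldehyde | O=Cc1ccc(OCOC)c(CC=C(C)C)c1OCOC | intermediate
11 | dimethyl (1-diazo-2-oxopropyl)phosphonate (Ohira–Bestmann reagent) | COP(=O)(OC)C(=[N+]=[N-])C(C)=O | starting material (reagent)
12 | 1-ethynyl-2,4-bis(methoxymethoxy)-3-(3-methylbut-2-enyl)benzene | C#Cc1ccc(OCOC)c(CC=C(C)C)c1OCOC | intermediate
13 | (±)-propargylic alcohol from 5 + 12 | OC(C#Cc1ccc(OCOC)c(CC=C(C)C)c1OCOC)c1c(OCC=C(C)C)cc(OCOC)cc1OCOC | intermediate (racemic; centre removed in step 8)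
14 | diaryl ynone (o-prenyloxyaryl alkynyl ketone) | O=C(C#Cc1ccc(OCOC)c(CC=C(C)C)c1OCOC)c1c(OCC=C(C)C)cc(OCOC)cc1OCOC | intermediate
15 | Kuwanon T tetrakis(methoxymethyl) ether | COCOc1cc(OCOC)c2c(c1)oc(-c1ccc(OCOC)c(CC=C(C)C)c1OCOC)c(CC=C(C)C)c2=O | intermediate
16 | Kuwanon T | CC(C)=CCc1c(O)ccc(-c2oc3cc(O)cc(O)c3c(=O)c2CC=C(C)C)c1O | target

## Summary

**Total step count:** 10

**Longest linear sequence:** 8 steps (resorcinol → 7 → 8 → 10 → 12 → 13 → 14 → 15 → 16); the A-ring branch is 2 steps.

**Three steps most likely to fail:**

1. **Step 9 (proposed Pd-catalysed cyclisation/prenyl transfer).** Risks are protonation to the 3-H flavone, 5-exo closure to an aurone, C-prenylation of the electron-rich A-ring, and reverse (branched) prenyl transfer.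
   Fallback (known chemistry): the classical Baker–Venkataraman route. Pinnick-oxidise 10 to the benzoic acid and esterify it with 2-hydroxy-4,6-bis(methoxymethoxy)acetophenone (from commercial 2,4,6-trihydroxyacetophenone). Base-mediated acyl migration gives the 1,3-diketone, which is C-prenylated with prenyl bromide/K2CO3 and cyclodehydrated (NaOAc/AcOH) to 15. Step 10 is unchanged.

2. **Step 10 (global MOM removal).** The risk is acid-induced cyclisation of the 3'-prenyl group onto the 2'- or 4'-OH (chroman formation) or alkene hydration.
   Fallback: change the protecting-group strategy to SEM ethers throughout (SEMCl in steps 1 and 3; SEM also directs the ortho-lithiations). The final unmasking is then fluoride-mediated (TBAF/DMPU, heat) and no Brønsted acid ever meets the prenylated phenols.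

3. **Step 5 (second ortho-lithiation/formylation of prenyl arene 8).** The risk is competing deprotonation at the benzylic/allylic CH2.
   Fallback: make 10 without organolithium chemistry. Direct C3-prenylation of commercial 2,4-dihydroxybenzaldehyde with prenyl bromide in aqueous KOH (phenoxide C-alkylation, modest yield, 3-isomer separable), then bis-MOM protection (MOMCl, NaH) gives 10.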